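## Retrosynthetic overview

- Pakyonol ⇐ its O‑isopropyl ether ⇐ a macrocyclic benzylic phenyl sulfone (BCl3 dealkylation; Mg/MeOH desulfonylation).
- Macrocyclic sulfone ⇐ open‑chain A–B–C–D sulfone/aryl chloride: the sulfonyl‑stabilised carbanion at the end of the ring A side chain is arylated by an aryne generated on ring D. This closes the 20‑membered ring, the only ring formed; all four benzene rings are bought.
- Enabling feature: ring D is a meta‑phenylene with the ether O on C1, the benzylic CH2 on C3 and an unsubstituted C2–H between them. This is the pattern left when a nucleophile adds to a C2≡C3 aryne at the carbon remote from oxygen and C2 is then protonated; a 3‑chloro substituent serves as the traceless aryne precursor.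
- Open‑chain precursor ⇐ B‑alkyl Suzuki coupling of a ring C–D styrene (SNAr ether, Wittig) with a ring A–B aryl bromide (Knoevenagel–decarboxylation, hydrogenation, Chan–Lam ether).

Key step: step 8

Remark: the target has no stereocentre and the macrocycle is assumed to be conformationally mobile, so no atropisomer has to be controlled. Ring A is the methoxy ring, ring B the para‑phenylene bonded to it through O, ring C the hydroxylated ring, ring D the meta‑phenylene.

## Route

Step 1
Reactants: 1 4‑fluoro‑3‑hydroxybenzaldehyde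
Product: 2 4‑fluoro‑3‑(propan‑2‑yloxy)benzaldehyde
Conditions: 2‑bromopropane (1.5 equiv), K2CO3 (2 equiv), DMF, 60 °C
Reagents that add atoms: 2‑bromopropane, CC(C)Br
Why: Williamson etherification of the phenoxide; the isopropyl ether is chosen because it should survive lithium amide bases and is cleaved by BCl3 without loss of an aryl methyl ether.

Step 2
Reactants: 2 4‑fluoro‑3‑(propan‑2‑yloxy)benzaldehyde; 3 3‑chlorophenol
Product: 4 4‑(3‑chlorophenoxy)‑3‑(propan‑2‑yloxy)benzaldehyde
Conditions: K2CO3 (2 equiv), DMF, 130 °C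
Reagents that add atoms: none
Why: SNAr displacement of the fluoride para to the formyl group by the phenoxide (Meisenheimer pathway); the chloride of the nucleophile is unactivated and should stay.

Step 3
Reactants: 4 4‑(3‑chlorophenoxy)‑3‑(propan‑2‑yloxy)benzaldehyde
Product: 5 1‑(3‑chlorophenoxy)‑4‑ethenyl‑2‑(propan‑2‑yloxy)benzene
Conditions: Ph3PCH3Br (1.3 equiv), KOt‑Bu (1.25 equiv), THF, 0 °C to rt
Reagents that add atoms: methyltriphenylphosphonium bromide, C[P+](c1ccccc1)(c1ccccc1)c1ccccc1.[Br-]
Why: Wittig methylenation of an aromatic aldehyde with the non‑stabilised ylide; aryl chloride and ethers are inert.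

Step 4
Reactants: 6 isovanillin (3‑hydroxy‑4‑methoxybenzaldehyde); 7 (phenylsulfonyl)acetic acid
Product: 8 (E)‑2‑methoxy‑5‑[2‑(phenylsulfonyl)ethenyl]phenol
Conditions: BnNH2 (cat.), AcOH, reflux
Reagents that add atoms: none
Why: Knoevenagel condensation with decarboxylation (Doebner type) should give the thermodynamically preferred E‑vinyl sulfone and tolerates the free phenol.

Step 5
Reactants: 8 (E)‑2‑methoxy‑5‑[2‑(phenylsulfonyl)ethenyl]phenol
Product: 9 2‑methoxy‑5‑[2‑(phenylsulfonyl)ethyl]phenol
Conditions: H2 (1 atm), 10% Pd/C, EtOAc–EtOH, rt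
Reagents that add atoms: none
Why: catalytic hydrogenation of the conjugated C=C; sulfone, phenol and methyl ether are untouched, and no halogen is present at this stage.

Step 6
Reactants: 9 2‑methoxy‑5‑[2‑(phenylsulfonyl)ethyl]phenol; 10 (4‑bromophenyl)boronic acid
Product: 11 2‑(4‑bromophenoxy)‑1‑methoxy‑4‑[2‑(phenylsulfonyl)ethyl]benzene
Conditions: Cu(OAc)2 (1 equiv), pyridine (5 equiv), 4 Å MS, CH2Cl2, dry air (terminal oxidant), rt
Reagents that add atoms: none
Why: Chan–Lam–Evans oxidative O‑arylation forms the A–O–B diaryl ether at room temperature and leaves the C–Br bond for the next coupling.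

Step 7
Reactants: 5 1‑(3‑chlorophenoxy)‑4‑ethenyl‑2‑(propan‑2‑yloxy)benzene; 11 2‑(4‑bromophenoxy)‑1‑methoxy‑4‑[2‑(phenylsulfonyl)ethyl]benzene
Product: 13 1‑(3‑chlorophenoxy)‑4‑[2‑(4‑{2‑methoxy‑5‑[2‑(phenylsulfonyl)ethyl]phenoxy}phenyl)ethyl]‑2‑(propan‑2‑yloxy)benzene, via B‑alkyl‑9‑BBN adduct 12 (not isolated)
Conditions: 9‑BBN (1.3 equiv), THF, 0 °C to rt; then 11, Pd(dppf)Cl2 (5 mol %), 3 M aq K3PO4, DMF, 60 °C
Reagents that add atoms: none
Why: anti‑Markovnikov hydroboration of the styrene followed by B‑alkyl Suzuki–Miyaura coupling builds the B–C bibenzyl directly; the aryl bromide reacts while the electron‑rich aryl chloride should be inert to Pd(dppf) at 60 °C.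

Step 8
Reactants: 13 1‑(3‑chlorophenoxy)‑4‑[2‑(4‑{2‑methoxy‑5‑[2‑(phenylsulfonyl)ethyl]phenoxy}phenyl)ethyl]‑2‑(propan‑2‑yloxy)benzene
Product: 16 rac‑macrocyclic benzylic sulfone (O‑isopropylpakyonol carrying PhSO2 on the CH2 bonded to ring D), via dilithio species 14 (not isolated), via lithiated aryne 15 (not isolated)
Conditions: LiTMP (3 equiv), THF (1 mM), −78 °C, then slowly to −20 °C; aq NH4Cl
Reagents that add atoms: none
Why: Proposed new method: LiTMP deprotonates the sulfone α‑CH2 and then lithiates ring D at C2, the C–H flanked by the aryloxy oxygen and chlorine, to give 14, which loses LiCl on warming to the 3‑aryloxybenzyne 15 (C2≡C3 of ring D); the tethered α‑sulfonyl carbanion adds to C3 and the resulting C2 aryllithium is protonated by the adjacent benzylic sulfone C–H or TMPH and finally on quench. The closest known reaction types are the intermolecular arylation of α‑sulfonyl and α‑cyano carbanions by 3‑alkoxybenzynes made from 3‑haloanisoles with lithium amides, and Bunnett‑type intramolecular carbanion–aryne closures, which are established for four‑ to seven‑membered rings but not for macrocycles. The single ring closed is the 20‑membered macrocycle, in a 20‑endo‑dig mode, since both aryne carbons end up in the ring. The sulfonyl‑bearing carbon becomes a stereocentre that is formed racemic without control and is erased in step 9. The step needs attack at C3 and not at C2 (which would give a 19‑membered ortho isomer); this is secured by the inductively withdrawing aryloxy group on C1, which distorts the aryne so that C3 is the more electrophilic carbon and puts the developing negative charge on C2 next to oxygen. It also needs ring closure to outrun intermolecular capture, which 1 mM concentration, slow unimolecular release of the aryne and a hindered, poorly nucleophilic amide base should secure, and the isopropyl ether keeps the ring C oxygen from closing a dibenzodioxin onto the aryne.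

Step 9
Reactants: 16 rac‑macrocyclic benzylic sulfone
Product: 17 O‑isopropylpakyonol
Conditions: Mg turnings (20 equiv, I2‑activated), MeOH–THF, rt to 50 °C
Reagents that add atoms: none
Why: single‑electron reductive desulfonylation of a benzylic aryl sulfone (Mg/MeOH) replaces C–S by C–H and removes the only stereocentre; aryl ethers are not reduced.

Step 10
Reactants: 17 O‑isopropylpakyonol
Product: 18 pakyonol
Conditions: BCl3 (3 equiv), CH2Cl2, −78 °C to 0 °C; then MeOH, H2O
Reagents that add atoms: none
Why: Lewis‑acid dealkylation with BCl3 cleaves the secondary isopropyl aryl ether far faster than the methyl aryl ether and leaves both diaryl ethers intact.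

## Compound list

1 | 4‑fluoro‑3‑hydroxybenzaldehyde | O=Cc1ccc(F)c(O)c1 | starting material
2 | 4‑fluoro‑3‑(propan‑2‑yloxy)benzaldehyde | CC(C)Oc1cc(C=O)ccc1F | intermediate
3 | 3‑chlorophenol | Oc1cccc(Cl)c1 | starting material
4 | 4‑(3‑chlorophenoxy)‑3‑(propan‑2‑yloxy)benzaldehyde | CC(C)Oc1cc(C=O)ccc1Oc1cccc(Cl)c1 | intermediate
5 | 1‑(3‑chlorophenoxy)‑4‑ethenyl‑2‑(propan‑2‑yloxy)benzene | CC(C)Oc1cc(C=C)ccc1Oc1cccc(Cl)c1 | intermediate
6 | isovanillin (3‑hydroxy‑4‑methoxybenzaldehyde) | COc1ccc(C=O)cc1O | starting material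
7 | (phenylsulfonyl)acetic acid | OC(=O)CS(=O)(=O)c1ccccc1 | starting material
8 | (E)‑2‑methoxy‑5‑[2‑(phenylsulfonyl)ethenyl]phenol | COc1ccc(/C=C/S(=O)(=O)c2ccccc2)cc1O | intermediate
9 | 2‑methoxy‑5‑[2‑(phenylsulfonyl)ethyl]phenol | COc1ccc(CCS(=O)(=O)c2ccccc2)cc1O | intermediate
10 | (4‑bromophenyl)boronic acid | OB(O)c1ccc(Br)cc1 | starting material
11 | 2‑(4‑bromophenoxy)‑1‑methoxy‑4‑[2‑(phenylsulfonyl)ethyl]benzene | COc1ccc(CCS(=O)(=O)c2ccccc2)cc1Oc1ccc(Br)cc1 | intermediate
12 | 9‑{2‑[4‑(3‑chlorophenoxy)‑3‑(propan‑2‑yloxy)phenyl]ethyl}‑9‑borabicyclo[3.3.1]nonane (not isolated) | CC(C)Oc1cc(CCB2C3CCCC2CCC3)ccc1Oc1cccc(Cl)c1 | intermediate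
13 | 1‑(3‑chlorophenoxy)‑4‑[2‑(4‑{2‑methoxy‑5‑[2‑(phenylsulfonyl)ethyl]phenoxy}phenyl)ethyl]‑2‑(propan‑2‑yloxy)benzene | COc1ccc(CCS(=O)(=O)c2ccccc2)cc1Oc1ccc(CCc2ccc(Oc3cccc(Cl)c3)c(OC(C)C)c2)cc1 | intermediate
14 | dilithio species of 13: Li on the sulfonyl α‑carbon and on ring D C2, between O and Cl (not isolated) | COc1ccc(CC([Li])S(=O)(=O)c2ccccc2)cc1Oc1ccc(CCc2ccc(Oc3cccc(Cl)c3[Li])c(OC(C)C)c2)cc1 | intermediate
15 | α‑lithio sulfone carrying the 3‑aryloxybenzyne on ring D (not isolated) | COc1ccc(CC([Li])S(=O)(=O)c2ccccc2)cc1Oc1ccc(CCc2ccc(OC3=CC=CC#C3)c(OC(C)C)c2)cc1 | intermediate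
16 | rac‑macrocyclic benzylic sulfone: O‑isopropylpakyonol with PhSO2 on the CH2 bonded to ring D | COc1ccc2cc1Oc1ccc(cc1)CCc1ccc(c(OC(C)C)c1)Oc1cccc(c1)C(S(=O)(=O)c1ccccc1)C2 | intermediate
17 | O‑isopropylpakyonol | COc1ccc2cc1Oc1ccc(cc1)CCc1ccc(c(OC(C)C)c1)Oc1cccc(c1)CC2 | intermediate
18 | pakyonol | COc1ccc2cc1Oc1ccc(cc1)CCc1ccc(c(O)c1)Oc1cccc(c1)CC2 | target

## Summary and fallbacks

Total step count: 10. Longest linear sequence: 7 steps (steps 1–3 or 4–6, then 7–10).

Steps most likely to fail:

Step 8 (key step, proposed new method). The aryne may be captured intermolecularly (oligomerisation, amide addition) faster than the 20‑membered ring closes, or lithiation may occur at another site. The fallback forms the same bond by known chemistry, sets out from 13 and comes back at 17. Treatment of 13 with KOt‑Bu in DMSO–THF should eliminate benzenesulfinate from the 2‑arylethyl sulfone to give the seco‑styrene 1‑(3‑chlorophenoxy)‑4‑{2‑[4‑(5‑ethenyl‑2‑methoxyphenoxy)phenyl]ethyl}‑2‑(propan‑2‑yloxy)benzene F1. Hydroboration with 9‑BBN would give the B‑alkyl‑9‑BBN adduct of the seco‑styrene F2, which is not isolated. Slow addition of this borane to Pd(OAc)2/SPhos and K3PO4 in THF–water at 70 °C under high dilution should close the ring by an intramolecular B‑alkyl Suzuki–Miyaura coupling at the aryl chloride, a known macrocyclisation type, and deliver 17 directly.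

Step 9. Electron transfer to the hindered, poorly soluble macrocyclic sulfone may stall, or base‑induced loss of sulfinate may compete. The fallback turns that elimination into the intended path, sets out from 16 and comes back at 17. KOt‑Bu in THF should eliminate benzenesulfinic acid to give the macrocyclic stilbene, O‑isopropyl‑didehydropakyonol F3, with alkene geometry of no consequence. Hydrogenation over Pd/C in EtOAc would then give 17.

Step 6. O‑Arylation of the ortho‑methoxy phenol may be slow, with oxidation or protodeboronation of the boronic acid consuming the partner. The fallback sets out from 9 and comes back at 11. It is a copper‑catalysed Ullmann ether coupling of 9 with 1‑bromo‑4‑iodobenzene (CuI, picolinic acid, K3PO4, DMSO, 85 °C), which should react selectively at the C–I bond; no new compound is made (F0).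

Further compounds
F1 | step 8 | 1‑(3‑chlorophenoxy)‑4‑{2‑[4‑(5‑ethenyl‑2‑methoxyphenoxy)phenyl]ethyl}‑2‑(propan‑2‑yloxy)benzene | COc1ccc(C=C)cc1Oc1ccc(CCc2ccc(Oc3cccc(Cl)c3)c(OC(C)C)c2)cc1
F2 | step 8 | B‑alkyl‑9‑BBN adduct of the seco‑styrene (not isolated) | COc1ccc(CCB2C3CCCC2CCC3)cc1Oc1ccc(CCc2ccc(Oc3cccc(Cl)c3)c(OC(C)C)c2)cc1
F3 | step 9 | macrocyclic stilbene, O‑isopropyl‑didehydropakyonol (alkene geometry not controlled) | COc1ccc2cc1Oc1ccc(cc1)CCc1ccc(c(OC(C)C)c1)Oc1cccc(c1)C=C2
F0 | step 6 | none | none
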